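## Analysis of the target

Target 33 is a B-type proanthocyanidin. Its upper unit is (−)-epiafzelechin 3-O-gallate (phloroglucinol ring A, pyran ring C, 4-hydroxyphenyl ring B), bonded from C4 to C8 of (−)-epicatechin 3-O-gallate (ring D, pyran ring F, catechol ring E). There are five stereocentres. Upper C2, C3 and C4 are R,R,R, with ring B cis to the C3 ester and the C3 ester trans to the C4 aryl group; lower C2 and C3 are R,R, as in natural epicatechin 1. The molecule carries thirteen free phenols, two gallate esters on hindered axial alcohols, and a doubly benzylic C4 between two phloroglucinol rings whose bond to ring D is cleaved by acid. The hard points are the bond from C4 to the di-ortho-substituted C8, the 2,3-cis/3,4-trans triad of ring C, and the tendency of C2, a 4-oxybenzylic ether carbon, to ionise. The lower unit can be bought with both stereocentres in place, so only the three upper ones have to be made. The plan rests on ring A: it is a phloroglucinol with one carbon substituent (C4 on C4a) between two equivalent oxygens on C5 and C8a, and is therefore symmetric about the C4a–C7 axis. A Claisen closure between C4a and C8a of a 3,5-dioxo ester delivers exactly such a ring, and either flanking hydroxyl can later become O1.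

## Retrosynthetic reasoning

**Esters and ethers last.** 33 goes back to 32 by cutting thirteen benzyl O–C bonds in one hydrogenolysis, and 32 goes back to diol 29 and acid 30 by cutting the two ester C–O bonds. The gallates are placed at the very end because no ester of this kind would survive the organometallic and amide-base steps. Benzyl is the only phenol protecting group, so one operation frees all phenols.

**Ring C.** From 29 back to 27 only protecting groups change (silyl ether on the lower O3, acetal on the upper O3, two benzyl ethers on ring A). In 26 the O1–C2 bond is cut, which leads to phenol–alcohol 25. Because ring A in 25 is symmetric, either ortho hydroxyl closes to the same flavan. The forward reaction has to form the ether with inversion at the benzylic C2, so the C2 oxygen must be anti to the C3 oxygen, and the C3 oxygen must stay blocked so that no epoxide forms.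

**Ring A (key disconnection).** 25 comes from silyl ether 24, and 24 is opened at the C4a–C8a bond to the methyl 3,5-dioxo ester 21. This cut is chosen because it turns the only ring without a regiochemical question into an acyclic chain. The three stereocentres can then be set on small, conformationally defined intermediates, and C4 sits beta, not alpha, to the nearest carbonyl. The forward step must achieve C-acylation at C4a and aromatisation.

**Polyketide chain.** 21 is cut between C5 and C6 into Weinreb amide 18 and methyl acetoacetate 19, used as its dianion 20. Four carbons of ring A come from 19 in one step, and the amide stops the addition at the ketone stage.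

**C2 configuration.** 18 goes back through alcohol 17 and ketone 16 to the C2-epimeric alcohol 15, and 15 to lactone 14 by closing the amide back to the ester. The detour is needed because the conjugate addition below is reliable only on the 5,6-cis lactone (C2 oxygen syn to the C3 oxygen), whereas the ether closure needs the anti arrangement. The ketone permits a chelation-controlled reduction that sets the anti alcohol.

**C4–C8 bond.** 14 is cut between C4 and C8 of ring D into the unsaturated lactone 10 and cuprate 12, made from bromide 4 through aryllithium 11. The bond is made here, before ring A exists, because C4 is then the β-carbon of an enoate and accepts an aryl nucleophile. An acyclic (E)-enoate would be expected to give the 3,4-anti adduct, the usual outcome with γ-alkoxy enoates, and that is the wrong diastereomer. In cis-lactone 10 the acetal oxygen and ring B lie on one face, so attack from the other face gives the required trans relationship between the C3 oxygen and the new aryl group.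

**Lactone.** 10 is cut at the C4=C4a double bond (ring-closing metathesis of acrylate 9), at the ester C–O bond (alcohol 8), and between C2 and C3 (aldehyde 5 and allyl ether 6 through allylborane 7). One reagent-controlled step sets both oxygen-bearing stereocentres and delivers the C3 oxygen already protected.

**Lower unit.** Bromide 4 goes back through 3 and 2 to epicatechin 1 by silylation, bromination at C8 and phenol benzylation. No stereocentre of the lower unit is made or touched.

## Alternatives that were turned down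

**Alternative 1:** Ring F of the lower unit is cut at C3–C4 and O1–C2 (retro [4+2]). This leads to salicyl alcohol A1, a ring D that already carries the complete upper unit at C8, and to (Z)-enol gallate A3. In the forward step A1 is dehydrated to ortho-quinone methide A2, which adds A3 with inverse electron demand to give the perbenzylated target A4 (the same compound as 32).
- For it: it is convergent, the Z geometry is transferred suprafacially into the 2,3-cis relationship, and the lower gallate arrives without acylating a hindered alcohol. On these points it is stronger than the chosen route.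
- Against it: A2 is planar and its nearest stereocentres lie in the upper unit beyond C8, so the two faces are hardly distinguished and both cis arrays of the lower unit are expected. An enol ester is a weak partner for a quinone methide, and self-condensation of A2 competes. A1 still requires the upper unit with its C4–aryl bond, so the hardest bond is only moved upstream.
- Comparison: the chosen route takes the lower stereocentres unchanged from 1 and makes the C4–C8 bond under substrate control on a small lactone. In exchange it accepts a late double esterification.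

**Alternative 2:** Ring D is taken apart into diazo enone A5 and siloxyalkyne A7, which sits on C4 of a finished upper flavan. On irradiation A5 undergoes Wolff rearrangement to vinylketene A6; [2+2] addition to A7, four-electron ring opening and six-electron closure give ring D phenol A8.
- For it: the unsymmetrical ring D is assembled with defined regiochemistry, and the C4 substituent is introduced as a small alkyne nucleophile and not as a hindered aryl group. The benzannulation also has broader precedent than a polyanion Claisen closure. On both points it is stronger than the chosen key step.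
- Against it: the lower unit must be built from an open chain with two new stereocentres and then cyclised, which discards the chiral pool. The upper flavan has to exist beforehand, so both pyran rings and all five stereocentres are made by synthesis. Diazo ketone and siloxyalkyne are sensitive partners at a late stage.
- Comparison: the chosen route builds the symmetric ring A, where orientation does not matter, and keeps the lower unit intact; this saves the steps Alternative 2 spends on the lower chain and on a second ring closure.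

**Alternative 3:** Ring C is cut at C2=C3. Diene A9 carries an α-aryl vinyl ether on O1 and a vinyl group on C4. Ruthenium-carbene-catalysed ring-closing metathesis joins the two alkenes, with loss of the two terminal methylene groups, to give the 2,4-diaryl-4H-chromene A10.
- For it: the ring closure is robust and makes no demand on C2, so it is stronger than an ether closure at an ionisable benzylic carbon.
- Against it: A10 has neither the C3 oxygen nor the C2 hydrogen. Hydroboration adds hydrogen and boron syn and anti to the C4 aryl group, which gives the 2,3-trans isomer with ring B on the wrong face relative to C4; oxidation and reduction at C3 cannot repair C2. The doubly benzylic, allylic C4 of A9 invites alkene migration into conjugation, and its enantioselective construction is left open.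
- Comparison: the chosen route sets C2, C3 and C4 before ring C is closed and needs no redox correction on the flavan; it pays with a closure that depends on clean inversion.

Key step: step 13

Remarks on the chemistry assumed:
- Allyl methoxymethyl ether 6 and (−)-Ipc2BOMe are taken as purchasable.
- The (−)-Ipc2B reagent is assumed to attack the Si face of 5, as with other aryl aldehydes.
- In names, ArD = (2R,3R)-5,7-bis(benzyloxy)-2-[3,4-bis(benzyloxy)phenyl]-3-[(tert-butyldimethylsilyl)oxy]chroman-8-yl.

## Route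

Step 1
Reactants: 1 (−)-epicatechin
Product: 2 5,7,3',4'-tetra-O-benzyl-(−)-epicatechin
Conditions: BnBr (4.4 equiv), K2CO3, DMF, 0 °C → rt, argon
Reagents that add atoms: benzyl bromide, BrCc1ccccc1
Why: Williamson ether synthesis; K2CO3 deprotonates only the four phenols, so the C3 alcohol stays free and no stereocentre is touched.

Step 2
Reactants: 2 5,7,3',4'-tetra-O-benzyl-(−)-epicatechin
Product: 3 8-bromo-5,7,3',4'-tetra-O-benzyl-(−)-epicatechin
Conditions: NBS (1.0 equiv), CH2Cl2, −40 °C → rt
Reagents that add atoms: N-bromosuccinimide, O=C1CCC(=O)N1Br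
Why: Electrophilic aromatic bromination; of the two free positions of ring D, C8 between the C7 ether and the pyran oxygen is the more nucleophilic one in this ether, so monobromination should occur there.

Step 3
Reactants: 3 8-bromo-5,7,3',4'-tetra-O-benzyl-(−)-epicatechin
Product: 4 8-bromo-3-O-(tert-butyldimethylsilyl)-5,7,3',4'-tetra-O-benzyl-(−)-epicatechin (ArD–Br)
Conditions: TBSCl, imidazole, DMF, rt
Reagents that add atoms: tert-butyldimethylsilyl chloride, CC(C)(C)[Si](C)(C)Cl
Why: Silylation of the secondary alcohol, which would otherwise quench the aryllithium of step 7; the silyl ether is inert to all bases used later.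

Step 4
Reactants: 5 4-(benzyloxy)benzaldehyde, 6 allyl methoxymethyl ether
Product: 8 (1R,2R)-1-[4-(benzyloxy)phenyl]-2-(methoxymethoxy)but-3-en-1-ol, via [(Z)-3-(methoxymethoxy)allyl]diisopinocampheylborane 7 (not isolated)
Conditions: 6, s-BuLi, THF, −78 °C; (−)-Ipc2BOMe; BF3·OEt2; then 5, −78 °C; NaOH, H2O2, rt
Reagents that add atoms: none
Why: Brown alkoxyallylboration; the Z-configured allylborane reacts through a closed chair transition state and gives the syn product, and the isopinocampheyl groups from (+)-α-pinene direct the allyl group to the Si face of 5, which sets C2 and C3 as 1R,2R.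

Step 5
Reactants: 8 (1R,2R)-1-[4-(benzyloxy)phenyl]-2-(methoxymethoxy)but-3-en-1-ol
Product: 9 (1R,2R)-1-[4-(benzyloxy)phenyl]-2-(methoxymethoxy)but-3-en-1-yl acrylate
Conditions: acryloyl chloride, iPr2NEt, DMAP (cat.), CH2Cl2, −20 → 0 °C
Reagents that add atoms: acryloyl chloride, C=CC(=O)Cl
Why: O-acylation of a secondary alcohol with retention; the low temperature suppresses amine addition to the acrylate.

Step 6
Reactants: 9 (1R,2R)-1-[4-(benzyloxy)phenyl]-2-(methoxymethoxy)but-3-en-1-yl acrylate
Product: 10 (5R,6R)-6-[4-(benzyloxy)phenyl]-5-(methoxymethoxy)-5,6-dihydro-2H-pyran-2-one (5,6-cis)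
Conditions: second-generation Grubbs catalyst RuCl2(=CHPh)(H2IMes)(PCy3) (5 mol %), CH2Cl2 (0.01 M), 40 °C
Reagents that add atoms: none
Why: Ring-closing metathesis of an acrylate of a homoallylic alcohol to a dihydropyranone; the ring enforces the cis alkene, and the syn arrangement of 8 becomes the 5,6-cis lactone.

Step 7
Reactants: 4 ArD–Br, 10 (5R,6R)-6-[4-(benzyloxy)phenyl]-5-(methoxymethoxy)-5,6-dihydro-2H-pyran-2-one
Product: 14 (4R,5R,6R)-4-ArD-6-[4-(benzyloxy)phenyl]-5-(methoxymethoxy)tetrahydro-2H-pyran-2-one, via C8 aryllithium 11 (not isolated), via lithium diarylcuprate 12 (not isolated), via trimethylsilyl ketene acetal 13 (not isolated)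
Conditions: 4 (2.2 equiv), t-BuLi (4.4 equiv), THF, −78 °C; CuI (1.1 equiv), Me2S, −78 → −40 °C; Me3SiCl, then 10, −78 → −30 °C; aq. NH4Cl/NH3
Reagents that add atoms: none
Why: Bromine–lithium exchange, formation of the Gilman cuprate and silyl-chloride-accelerated conjugate addition to an unsaturated lactone. The aryl group enters C4 axially, anti to the pseudo-axial C5 acetal oxygen and to the C6 aryl group, which lie on the same face, so both substituents direct to the 4R configuration (4,5-trans). The acetal oxygen is a poor leaving group and should survive.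

Step 8
Reactants: 14 (4R,5R,6R)-4-ArD-6-[4-(benzyloxy)phenyl]-5-(methoxymethoxy)tetrahydro-2H-pyran-2-one
Product: 15 (3R,4R,5R)-3-ArD-5-[4-(benzyloxy)phenyl]-5-hydroxy-N-methoxy-4-(methoxymethoxy)-N-methylpentanamide
Conditions: MeNH(OMe)·HCl, iPrMgCl, THF, −20 → 0 °C
Reagents that add atoms: N,O-dimethylhydroxylamine hydrochloride, CNOC.Cl
Why: Weinreb aminolysis of a lactone by the chloromagnesium amide; the C–O bond at C5 is not broken, so all three stereocentres are retained.

Step 9
Reactants: 15 (3R,4R,5R)-3-ArD-5-[4-(benzyloxy)phenyl]-5-hydroxy-N-methoxy-4-(methoxymethoxy)-N-methylpentanamide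
Product: 16 (3R,4R)-3-ArD-5-[4-(benzyloxy)phenyl]-N-methoxy-4-(methoxymethoxy)-N-methyl-5-oxopentanamide
Conditions: Dess–Martin periodinane, NaHCO3, CH2Cl2, 0 °C → rt
Reagents that add atoms: none
Why: Oxidation of the benzylic alcohol under buffered, non-basic conditions, which should leave the alpha-alkoxy stereocentre intact; it also removes the hydroxyl that could re-close the lactone.

Step 10
Reactants: 16 (3R,4R)-3-ArD-5-[4-(benzyloxy)phenyl]-N-methoxy-4-(methoxymethoxy)-N-methyl-5-oxopentanamide
Product: 17 (3R,4R,5S)-3-ArD-5-[4-(benzyloxy)phenyl]-5-hydroxy-N-methoxy-4-(methoxymethoxy)-N-methylpentanamide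
Conditions: Zn(BH4)2, Et2O–CH2Cl2, −40 → −10 °C
Reagents that add atoms: none
Why: Chelation-controlled (Cram cyclic model) reduction of an alpha-alkoxy ketone; zinc bridges the ketone and acetal oxygens, and hydride enters anti to the bulky C3 substituent of the chelate, which should give the 4,5-anti alcohol (5S). The Weinreb amide is not reduced.

Step 11
Reactants: 17 (3R,4R,5S)-3-ArD-5-[4-(benzyloxy)phenyl]-5-hydroxy-N-methoxy-4-(methoxymethoxy)-N-methylpentanamide
Product: 18 (3R,4R,5S)-3-ArD-5-[4-(benzyloxy)phenyl]-N-methoxy-4-(methoxymethoxy)-N-methyl-5-[(triethylsilyl)oxy]pentanamide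
Conditions: Et3SiCl, imidazole, DMF, rt
Reagents that add atoms: chlorotriethylsilane, CC[Si](Cl)(CC)CC
Why: Silylation of the secondary alcohol; the triethylsilyl ether blocks lactonisation and can later be removed in the presence of the tert-butyldimethylsilyl and acetal groups.

Step 12
Reactants: 18 (3R,4R,5S)-3-ArD-5-[4-(benzyloxy)phenyl]-N-methoxy-4-(methoxymethoxy)-N-methyl-5-[(triethylsilyl)oxy]pentanamide, 19 methyl acetoacetate
Product: 21 methyl (7R,8R,9S)-7-ArD-9-[4-(benzyloxy)phenyl]-8-(methoxymethoxy)-3,5-dioxo-9-[(triethylsilyl)oxy]nonanoate, via sodium lithium dienolate of methyl acetoacetate 20 (not isolated)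
Conditions: 19 (3 equiv), NaH, THF, 0 °C; n-BuLi, 0 °C; then 18, −78 → 0 °C; AcOH, aq. NH4Cl
Reagents that add atoms: none
Why: Acylation of the acetoacetate dianion at its terminal carbon by a Weinreb amide; the chelated tetrahedral intermediate prevents over-addition and gives the 3,5-dioxo ester on work-up. An excess of dianion is used because the product is the stronger acid.

Step 13
Reactants: 21 methyl (7R,8R,9S)-7-ArD-9-[4-(benzyloxy)phenyl]-8-(methoxymethoxy)-3,5-dioxo-9-[(triethylsilyl)oxy]nonanoate
Product: 24 2-[(1R,2R,3S)-1-ArD-3-[4-(benzyloxy)phenyl]-2-(methoxymethoxy)-3-[(triethylsilyl)oxy]propyl]benzene-1,3,5-triol, via trilithium trienolate 22 (not isolated), via cyclohexane-1,3,5-trione 23 (not isolated)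
Conditions: LiN(iPr)2 (4 equiv), THF (0.01 M, degassed), −78 °C → rt, then 50 °C; AcOH, aq. NH4Cl
Reagents that add atoms: none
Why: LiN(iPr)2 removes the C8 and C6 protons and, last, the C4a proton of 21; in trianion 22 the terminal and least stabilised carbon C4a attacks the ester carbonyl C8a, lithium methoxide leaves, and trione 23 is deprotonated at once and tautomerises to the phloroglucinolate, so aromatisation pulls the sequence forward. The closest known reaction type is the base-mediated Claisen (Dieckmann-type) cyclisation of 3,5-dioxo and 3,5,7-trioxo alkanoates to phloroglucinols, the laboratory counterpart of the chalcone-synthase closure. Ring A closes in the 6-(enolendo)-exo-trig mode, which is geometrically favoured. No stereocentre is formed; C2, C3 and C4 cannot epimerise because none is alpha to a carbonyl group, and beta-elimination is excluded because C4, the only beta-carbon, carries no leaving group. The selectivity needed is C-acylation at C4a and not O-acylation by the C5 enolate oxygen, which would give a 4-hydroxy-2-pyrone. Full deprotonation makes carbon the reactive site, and lactone formation can be reversed by the methoxide released, whereas the C–C closure ends in an aromatic trianion. The other conceivable closures (C8 onto C5, C4a onto C7) would form four-membered rings. The non-nucleophilic amide base avoids retro-Claisen cleavage of the diketone and leaves the benzyl, silyl and acetal ethers alone.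

Step 14
Reactants: 24 2-[(1R,2R,3S)-1-ArD-3-[4-(benzyloxy)phenyl]-2-(methoxymethoxy)-3-[(triethylsilyl)oxy]propyl]benzene-1,3,5-triol
Product: 25 2-[(1R,2R,3S)-1-ArD-3-[4-(benzyloxy)phenyl]-3-hydroxy-2-(methoxymethoxy)propyl]benzene-1,3,5-triol
Conditions: HF·pyridine, pyridine, THF, 0 °C, argon
Reagents that add atoms: none
Why: Fluoride cleavage of the triethylsilyl ether, which is much faster than that of the hindered tert-butyldimethylsilyl ether; the buffered medium should not ionise the benzylic alcohol or touch the acetal.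

Step 15
Reactants: 25 2-[(1R,2R,3S)-1-ArD-3-[4-(benzyloxy)phenyl]-3-hydroxy-2-(methoxymethoxy)propyl]benzene-1,3,5-triol
Product: 26 (2R,3R,4R)-4-ArD-2-[4-(benzyloxy)phenyl]-3-(methoxymethoxy)chroman-5,7-diol
Conditions: PPh3, DIAD, toluene–THF (0.005 M), 0 °C, argon
Reagents that add atoms: none
Why: Intramolecular Mitsunobu etherification; the alkoxyphosphonium ion at C2 is displaced by an ortho phenoxide in a 6-exo-tet closure with inversion, turning the anti alcohol into the 2R, 2,3-cis flavan. Both ortho hydroxyls give the same product, the para hydroxyl cannot reach C2, and the acetal on O3 prevents epoxide formation and destabilises a C2 cation.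

Step 16
Reactants: 26 (2R,3R,4R)-4-ArD-2-[4-(benzyloxy)phenyl]-3-(methoxymethoxy)chroman-5,7-diol
Product: 27 (2R,3R,4R)-5,7-bis(benzyloxy)-4-ArD-2-[4-(benzyloxy)phenyl]-3-(methoxymethoxy)chroman
Conditions: BnBr, K2CO3, DMF, rt
Reagents that add atoms: benzyl bromide, BrCc1ccccc1
Why: Williamson benzylation of the two remaining phenols; it keeps them out of the later acylation and ends the air sensitivity of ring A.

Step 17
Reactants: 27 (2R,3R,4R)-5,7-bis(benzyloxy)-4-ArD-2-[4-(benzyloxy)phenyl]-3-(methoxymethoxy)chroman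
Product: 28 (2R,3R,4R)-5,7-bis(benzyloxy)-4-ArD-2-[4-(benzyloxy)phenyl]chroman-3-ol
Conditions: Me2BBr, CH2Cl2, −78 °C; then THF, aq. NaHCO3
Reagents that add atoms: none
Why: Cleavage of the methoxymethyl ether by dimethylboron bromide, which attacks acetals at −78 °C while benzyl and silyl ethers are inert; the low temperature and short contact are chosen to spare the acid-sensitive C4–C8 bond.

Step 18
Reactants: 28 (2R,3R,4R)-5,7-bis(benzyloxy)-4-ArD-2-[4-(benzyloxy)phenyl]chroman-3-ol
Product: 29 5,7,4'-tri-O-benzyl-(−)-epiafzelechin-(4β→8)-5,7,3',4'-tetra-O-benzyl-(−)-epicatechin (both C3 hydroxyls free)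
Conditions: Bu4NF, AcOH, THF, rt → 40 °C
Reagents that add atoms: none
Why: Fluoride desilylation; buffered fluoride does not affect benzyl ethers or the stereocentres of either pyran ring.

Step 19
Reactants: 29 the diol of step 18, 30 3,4,5-tris(benzyloxy)benzoic acid
Product: 32 3,3''-bis-O-[3,4,5-tris(benzyloxy)benzoyl] derivative of 29, via 3,4,5-tris(benzyloxy)benzoyl chloride 31 (not isolated)
Conditions: 30 (4 equiv), (COCl)2, DMF (cat.), CH2Cl2, 0 °C → rt, evaporate; then 29, DMAP, pyridine–CH2Cl2, rt → 40 °C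
Reagents that add atoms: none
Why: Acylation of both axial secondary alcohols by the acid chloride through the acylpyridinium ion; the carbinol C–O bonds are not broken, so configuration is retained. The forcing acylating agent is needed for the upper hydroxyl next to the C4 aryl group.

Step 20
Reactants: 32 the bis-ester of step 19
Product: 33 (−)-epiafzelechin 3-O-gallate-(4β→8)-(−)-epicatechin 3-O-gallate (target)
Conditions: H2 (1 atm), Pd(OH)2 on carbon, THF–MeOH–H2O, rt
Reagents that add atoms: none
Why: Hydrogenolysis of thirteen benzyl aryl ethers under neutral conditions, which leave the gallate esters, the C4–C8 bond and the benzylic ring oxygens intact.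

## Compound list

1 | (−)-epicatechin | O[C@@H]1Cc2c(O)cc(O)cc2O[C@@H]1c1ccc(O)c(O)c1 | starting material
2 | 5,7,3',4'-tetra-O-benzyl-(−)-epicatechin | O[C@@H]1Cc2c(OCc3ccccc3)cc(OCc3ccccc3)cc2O[C@@H]1c1ccc(OCc2ccccc2)c(OCc2ccccc2)c1 | intermediate
3 | 8-bromo-5,7,3',4'-tetra-O-benzyl-(−)-epicatechin | O[C@@H]1Cc2c(OCc3ccccc3)cc(OCc3ccccc3)c(Br)c2O[C@@H]1c1ccc(OCc2ccccc2)c(OCc2ccccc2)c1 | intermediate
4 | 8-bromo-3-O-(tert-butyldimethylsilyl)-5,7,3',4'-tetra-O-benzyl-(−)-epicatechin (ArD–Br) | CC(C)(C)[Si](C)(C)O[C@@H]1Cc2c(OCc3ccccc3)cc(OCc3ccccc3)c(Br)c2O[C@@H]1c1ccc(OCc2ccccc2)c(OCc2ccccc2)c1 | intermediate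
5 | 4-(benzyloxy)benzaldehyde | O=Cc1ccc(OCc2ccccc2)cc1 | starting material
6 | allyl methoxymethyl ether | C=CCOCOC | starting material
7 | [(Z)-3-(methoxymethoxy)allyl]diisopinocampheylborane, Ipc groups from (+)-α-pinene | COCO/C=C\CB([C@@H]1C[C@@H]2C[C@H]([C@H]1C)C2(C)C)[C@@H]1C[C@@H]2C[C@H]([C@H]1C)C2(C)C | intermediate (not isolated)
8 | (1R,2R)-1-[4-(benzyloxy)phenyl]-2-(methoxymethoxy)but-3-en-1-ol | C=C[C@@H](OCOC)[C@H](O)c1ccc(OCc2ccccc2)cc1 | intermediate
9 | (1R,2R)-1-[4-(benzyloxy)phenyl]-2-(methoxymethoxy)but-3-en-1-yl acrylate | C=C[C@@H](OCOC)[C@H](OC(=O)C=C)c1ccc(OCc2ccccc2)cc1 | intermediate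
10 | (5R,6R)-6-[4-(benzyloxy)phenyl]-5-(methoxymethoxy)-5,6-dihydro-2H-pyran-2-one | O=C1C=C[C@@H](OCOC)[C@@H](c2ccc(OCc3ccccc3)cc2)O1 | intermediate
11 | C8 aryllithium ArD–Li | [Li]c2c(OCc5ccccc5)cc(OCc5ccccc5)c3c2O[C@H](c7ccc(OCc5ccccc5)c(OCc5ccccc5)c7)[C@H](O[Si](C)(C)C(C)(C)C)C3 | intermediate (not isolated)
12 | lithium diarylcuprate (ArD)2CuLi | [Li+].[Cu-](c2c(OCc5ccccc5)cc(OCc5ccccc5)c3c2O[C@H](c7ccc(OCc5ccccc5)c(OCc5ccccc5)c7)[C@H](O[Si](C)(C)C(C)(C)C)C3)c2c(OCc5ccccc5)cc(OCc5ccccc5)c3c2O[C@H](c7ccc(OCc5ccccc5)c(OCc5ccccc5)c7)[C@H](O[Si](C)(C)C(C)(C)C)C3 | intermediate (not isolated)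
13 | trimethylsilyl ketene acetal of 14 | C[Si](C)(C)OC1=C[C@H](c2c(OCc5ccccc5)cc(OCc5ccccc5)c3c2O[C@H](c7ccc(OCc5ccccc5)c(OCc5ccccc5)c7)[C@H](O[Si](C)(C)C(C)(C)C)C3)[C@@H](OCOC)[C@@H](c7ccc(OCc5ccccc5)cc7)O1 | intermediate (not isolated)
14 | (4R,5R,6R)-4-ArD-6-[4-(benzyloxy)phenyl]-5-(methoxymethoxy)tetrahydro-2H-pyran-2-one | O=C1C[C@H](c2c(OCc5ccccc5)cc(OCc5ccccc5)c3c2O[C@H](c7ccc(OCc5ccccc5)c(OCc5ccccc5)c7)[C@H](O[Si](C)(C)C(C)(C)C)C3)[C@@H](OCOC)[C@@H](c7ccc(OCc5ccccc5)cc7)O1 | intermediate
15 | (3R,4R,5R)-3-ArD-5-[4-(benzyloxy)phenyl]-5-hydroxy-N-methoxy-4-(methoxymethoxy)-N-methylpentanamide | CON(C)C(=O)C[C@H](c2c(OCc5ccccc5)cc(OCc5ccccc5)c3c2O[C@H](c7ccc(OCc5ccccc5)c(OCc5ccccc5)c7)[C@H](O[Si](C)(C)C(C)(C)C)C3)[C@@H](OCOC)[C@H](O)c7ccc(OCc5ccccc5)cc7 | intermediate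
16 | (3R,4R)-3-ArD-5-[4-(benzyloxy)phenyl]-N-methoxy-4-(methoxymethoxy)-N-methyl-5-oxopentanamide | CON(C)C(=O)C[C@H](c2c(OCc5ccccc5)cc(OCc5ccccc5)c3c2O[C@H](c7ccc(OCc5ccccc5)c(OCc5ccccc5)c7)[C@H](O[Si](C)(C)C(C)(C)C)C3)[C@@H](OCOC)C(=O)c7ccc(OCc5ccccc5)cc7 | intermediate
17 | (3R,4R,5S)-3-ArD-5-[4-(benzyloxy)phenyl]-5-hydroxy-N-methoxy-4-(methoxymethoxy)-N-methylpentanamide | CON(C)C(=O)C[C@H](c2c(OCc5ccccc5)cc(OCc5ccccc5)c3c2O[C@H](c7ccc(OCc5ccccc5)c(OCc5ccccc5)c7)[C@H](O[Si](C)(C)C(C)(C)C)C3)[C@@H](OCOC)[C@@H](O)c7ccc(OCc5ccccc5)cc7 | intermediate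
18 | (3R,4R,5S)-3-ArD-5-[4-(benzyloxy)phenyl]-N-methoxy-4-(methoxymethoxy)-N-methyl-5-[(triethylsilyl)oxy]pentanamide | CON(C)C(=O)C[C@H](c2c(OCc5ccccc5)cc(OCc5ccccc5)c3c2O[C@H](c7ccc(OCc5ccccc5)c(OCc5ccccc5)c7)[C@H](O[Si](C)(C)C(C)(C)C)C3)[C@@H](OCOC)[C@@H](O[Si](CC)(CC)CC)c7ccc(OCc5ccccc5)cc7 | intermediate
19 | methyl acetoacetate | COC(=O)CC(C)=O | starting material
20 | sodium lithium dienolate of methyl acetoacetate | [Li+].[Na+].COC([O-])=CC([O-])=C | intermediate (not isolated)
21 | methyl (7R,8R,9S)-7-ArD-9-[4-(benzyloxy)phenyl]-8-(methoxymethoxy)-3,5-dioxo-9-[(triethylsilyl)oxy]nonanoate | COC(=O)CC(=O)CC(=O)C[C@H](c2c(OCc5ccccc5)cc(OCc5ccccc5)c3c2O[C@H](c7ccc(OCc5ccccc5)c(OCc5ccccc5)c7)[C@H](O[Si](C)(C)C(C)(C)C)C3)[C@@H](OCOC)[C@@H](O[Si](CC)(CC)CC)c7ccc(OCc5ccccc5)cc7 | intermediate (key-step precursor)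
22 | trilithium trienolate of 21 (enolate geometry not defined) | [Li+].[Li+].[Li+].COC([O-])=CC([O-])=CC([O-])=C[C@H](c2c(OCc5ccccc5)cc(OCc5ccccc5)c3c2O[C@H](c7ccc(OCc5ccccc5)c(OCc5ccccc5)c7)[C@H](O[Si](C)(C)C(C)(C)C)C3)[C@@H](OCOC)[C@@H](O[Si](CC)(CC)CC)c7ccc(OCc5ccccc5)cc7 | intermediate (not isolated)
23 | 2-substituted cyclohexane-1,3,5-trione, keto tautomer of 24 | O=C1CC(=O)CC(=O)C1[C@H](c2c(OCc5ccccc5)cc(OCc5ccccc5)c3c2O[C@H](c7ccc(OCc5ccccc5)c(OCc5ccccc5)c7)[C@H](O[Si](C)(C)C(C)(C)C)C3)[C@@H](OCOC)[C@@H](O[Si](CC)(CC)CC)c7ccc(OCc5ccccc5)cc7 | intermediate (not isolated)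
24 | 2-[(1R,2R,3S)-1-ArD-3-[4-(benzyloxy)phenyl]-2-(methoxymethoxy)-3-[(triethylsilyl)oxy]propyl]benzene-1,3,5-triol | Oc1cc(O)cc(O)c1[C@H](c2c(OCc5ccccc5)cc(OCc5ccccc5)c3c2O[C@H](c7ccc(OCc5ccccc5)c(OCc5ccccc5)c7)[C@H](O[Si](C)(C)C(C)(C)C)C3)[C@@H](OCOC)[C@@H](O[Si](CC)(CC)CC)c7ccc(OCc5ccccc5)cc7 | intermediate (key-step product)
25 | 2-[(1R,2R,3S)-1-ArD-3-[4-(benzyloxy)phenyl]-3-hydroxy-2-(methoxymethoxy)propyl]benzene-1,3,5-triol | Oc1cc(O)cc(O)c1[C@H](c2c(OCc5ccccc5)cc(OCc5ccccc5)c3c2O[C@H](c7ccc(OCc5ccccc5)c(OCc5ccccc5)c7)[C@H](O[Si](C)(C)C(C)(C)C)C3)[C@@H](OCOC)[C@@H](O)c7ccc(OCc5ccccc5)cc7 | intermediate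
26 | (2R,3R,4R)-4-ArD-2-[4-(benzyloxy)phenyl]-3-(methoxymethoxy)chroman-5,7-diol | COCO[C@@H]1[C@@H](c2c(OCc5ccccc5)cc(OCc5ccccc5)c3c2O[C@H](c7ccc(OCc5ccccc5)c(OCc5ccccc5)c7)[C@H](O[Si](C)(C)C(C)(C)C)C3)c2c(O)cc(O)cc2O[C@@H]1c1ccc(OCc2ccccc2)cc1 | intermediate
27 | (2R,3R,4R)-5,7-bis(benzyloxy)-4-ArD-2-[4-(benzyloxy)phenyl]-3-(methoxymethoxy)chroman | COCO[C@@H]1[C@@H](c2c(OCc5ccccc5)cc(OCc5ccccc5)c3c2O[C@H](c7ccc(OCc5ccccc5)c(OCc5ccccc5)c7)[C@H](O[Si](C)(C)C(C)(C)C)C3)c2c(OCc3ccccc3)cc(OCc3ccccc3)cc2O[C@@H]1c1ccc(OCc2ccccc2)cc1 | intermediate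
28 | (2R,3R,4R)-5,7-bis(benzyloxy)-4-ArD-2-[4-(benzyloxy)phenyl]chroman-3-ol | O[C@@H]1[C@@H](c2c(OCc5ccccc5)cc(OCc5ccccc5)c3c2O[C@H](c7ccc(OCc5ccccc5)c(OCc5ccccc5)c7)[C@H](O[Si](C)(C)C(C)(C)C)C3)c2c(OCc3ccccc3)cc(OCc3ccccc3)cc2O[C@@H]1c1ccc(OCc2ccccc2)cc1 | intermediate
29 | 5,7,4'-tri-O-benzyl-(−)-epiafzelechin-(4β→8)-5,7,3',4'-tetra-O-benzyl-(−)-epicatechin | O[C@@H]1[C@@H](c2c(OCc5ccccc5)cc(OCc5ccccc5)c3c2O[C@H](c7ccc(OCc5ccccc5)c(OCc5ccccc5)c7)[C@H](O)C3)c2c(OCc3ccccc3)cc(OCc3ccccc3)cc2O[C@@H]1c1ccc(OCc2ccccc2)cc1 | intermediate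
30 | 3,4,5-tris(benzyloxy)benzoic acid | OC(=O)c1cc(OCc2ccccc2)c(OCc2ccccc2)c(OCc2ccccc2)c1 | starting material
31 | 3,4,5-tris(benzyloxy)benzoyl chloride | ClC(=O)c1cc(OCc2ccccc2)c(OCc2ccccc2)c(OCc2ccccc2)c1 | intermediate (not isolated)
32 | 3,3''-bis-O-[3,4,5-tris(benzyloxy)benzoyl] derivative of 29 | O=C(O[C@@H]1[C@@H](c2c(OCc5ccccc5)cc(OCc5ccccc5)c3c2O[C@H](c7ccc(OCc5ccccc5)c(OCc5ccccc5)c7)[C@H](OC(=O)c6cc(OCc5ccccc5)c(OCc5ccccc5)c(OCc5ccccc5)c6)C3)c2c(OCc3ccccc3)cc(OCc3ccccc3)cc2O[C@@H]1c1ccc(OCc2ccccc2)cc1)c1cc(OCc2ccccc2)c(OCc2ccccc2)c(OCc2ccccc2)c1 | intermediate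
33 | (−)-epiafzelechin 3-O-gallate-(4β→8)-(−)-epicatechin 3-O-gallate; upper unit 2R,3R,4R, lower unit 2R,3R | O=C(O[C@@H]1[C@@H](c2c(O)cc(O)c3c2O[C@H](c2ccc(O)c(O)c2)[C@H](OC(=O)c2cc(O)c(O)c(O)c2)C3)c2c(O)cc(O)cc2O[C@@H]1c1ccc(O)cc1)c1cc(O)c(O)c(O)c1 | target

## Step count and risks

Total: 20 steps. Longest linear sequence: 17 steps (from 5 through steps 4–20; the same length from 1 through steps 1–3 and 7–20).

Least certain steps:

**Step 13 (key step).**
- What may go wrong: in trianion 22 the ester is part of a β-keto ester enolate and is a weak electrophile, so cyclisation may not set in before the polyanion decomposes on warming. O-acylation to the pyrone may take over, and the branched C4 substituent adds steric compression at the nucleophilic carbon.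
- Fallback (from 2, back at 29): ring A is not built de novo; the C4–C8 bond is made by flavan-4-yl cation chemistry. Purchased (−)-epiafzelechin F1 is benzylated (BnBr, K2CO3, DMF) to 5,7,4'-tri-O-benzyl-(−)-epiafzelechin F2. DDQ in CH2Cl2 with 2-ethoxyethanol oxidises the benzylic C4 position and gives the 4β-(2-ethoxyethoxy) ether F3. Catalytic Me3SiOTf in CH2Cl2 at −78 °C ionises F3, and an excess of 2 captures the cation at C8, anti to the C3 hydroxyl, to give diol 29 directly.

**Step 7.**
- What may go wrong: transfer of the di-ortho-substituted aryl group from copper may be slow, so that the lactone is lost to enolisation or 1,2-addition and the aryl group ends up protonated.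
- Fallback (from 4 and 10, back at 14; no new compound, F0): reductive Heck hydroarylation. Zerovalent palladium, generated from Pd(OAc)2 and P(t-Bu)3, inserts into the C8–Br bond of 4. Syn carbopalladation of 10 should occur on the face anti to both ring substituents. The resulting palladium enolate has no syn β-hydrogen on C4 and is reduced by HCO2Na in DMF.

**Step 10 (with steps 8, 9 and 11).**
- What may go wrong: facial selectivity may be poor if the open Felkin mode competes with the zinc chelate, and hydroxy amides 15 and 17 may re-close to lactones on handling.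
- Fallback (from 15, back at 17): inversion by substitution in place of oxidation and reduction. Mitsunobu esterification of 15 with 4-nitrobenzoic acid (PPh3, DIAD, toluene) gives the inverted (5S) 4-nitrobenzoate F4, and K2CO3 in methanol releases 17.

**Step 15.**
- What may go wrong: the alkoxyphosphonium intermediate may ionise at the 4-benzyloxybenzylic carbon, which would erode the inversion at C2.
- Fallback (from 25, back at 26; no new compound, F0): closure by deliberate ionisation. A catalytic sulfonic acid (camphorsulfonic acid, CH2Cl2, −20 °C) generates the C2 cation and the ortho phenol captures it. The configuration at C2 would then be set by the chair-like transition state: the trans C3 and C4 substituents stay diaxial, because an equatorial C4 aryl group clashes with the C5 oxygen of ring A, and ring B takes the equatorial position, which is the 2,3-cis arrangement.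

## Further compounds

F1 | step 13 | (−)-epiafzelechin (purchased) | O[C@@H]1Cc2c(O)cc(O)cc2O[C@@H]1c1ccc(O)cc1
F2 | step 13 | 5,7,4'-tri-O-benzyl-(−)-epiafzelechin | O[C@@H]1Cc2c(OCc3ccccc3)cc(OCc3ccccc3)cc2O[C@@H]1c1ccc(OCc2ccccc2)cc1
F3 | step 13 | 4β-(2-ethoxyethoxy)-5,7,4'-tri-O-benzyl-(−)-epiafzelechin | O[C@@H]1[C@@H](OCCOCC)c2c(OCc3ccccc3)cc(OCc3ccccc3)cc2O[C@@H]1c1ccc(OCc2ccccc2)cc1
F0 | step 7 | none | none
F4 | step 10 | (3R,4R,5S)-3-ArD-5-[4-(benzyloxy)phenyl]-N-methoxy-4-(methoxymethoxy)-N-methyl-5-(4-nitrobenzoyloxy)pentanamide | CON(C)C(=O)C[C@H](c2c(OCc5ccccc5)cc(OCc5ccccc5)c3c2O[C@H](c7ccc(OCc5ccccc5)c(OCc5ccccc5)c7)[C@H](O[Si](C)(C)C(C)(C)C)C3)[C@@H](OCOC)[C@@H](OC(=O)c8ccc(cc8)[N+](=O)[O-])c7ccc(OCc5ccccc5)cc7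
F0 | step 15 | none | none
A1 | alternative 1 | ring D salicyl alcohol carrying the protected upper unit at C8 | O=C(c6cc(OCc5ccccc5)c(OCc5ccccc5)c(OCc5ccccc5)c6)O[C@@H]1[C@@H](c2c(OCc5ccccc5)cc(OCc5ccccc5)c(CO)c2O)c4c(OCc5ccccc5)cc(OCc5ccccc5)cc4O[C@@H]1c7ccc(OCc5ccccc5)cc7
A2 | alternative 1 | ortho-quinone methide from A1 | O=C(c6cc(OCc5ccccc5)c(OCc5ccccc5)c(OCc5ccccc5)c6)O[C@@H]1[C@@H](C2=C(OCc5ccccc5)C=C(OCc5ccccc5)C(=C)C2=O)c4c(OCc5ccccc5)cc(OCc5ccccc5)cc4O[C@@H]1c7ccc(OCc5ccccc5)cc7
A3 | alternative 1 | (Z)-2-[3,4-bis(benzyloxy)phenyl]ethenyl 3,4,5-tris(benzyloxy)benzoate | O=C(O/C=C\c1ccc(OCc2ccccc2)c(OCc2ccccc2)c1)c1cc(OCc2ccccc2)c(OCc2ccccc2)c(OCc2ccccc2)c1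
A4 | alternative 1 | perbenzylated target (same compound as 32) | O=C(c6cc(OCc5ccccc5)c(OCc5ccccc5)c(OCc5ccccc5)c6)O[C@@H]1[C@@H](c2c(OCc5ccccc5)cc(OCc5ccccc5)c3c2O[C@H](c7ccc(OCc5ccccc5)c(OCc5ccccc5)c7)[C@H](OC(=O)c6cc(OCc5ccccc5)c(OCc5ccccc5)c(OCc5ccccc5)c6)C3)c4c(OCc5ccccc5)cc(OCc5ccccc5)cc4O[C@@H]1c7ccc(OCc5ccccc5)cc7
A5 | alternative 2 | diazo enone carrying the open lower chain | [N-]=[N+]=CC(=O)/C(OCc1ccccc1)=C/C[C@@H](O[Si](C)(C)C(C)(C)C)[C@@H](O[Si](CC)(CC)CC)c1ccc(OCc2ccccc2)c(OCc2ccccc2)c1
A6 | alternative 2 | vinylketene from A5 | O=C=C/C(OCc1ccccc1)=C/C[C@@H](O[Si](C)(C)C(C)(C)C)[C@@H](O[Si](CC)(CC)CC)c1ccc(OCc2ccccc2)c(OCc2ccccc2)c1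
A7 | alternative 2 | upper flavan with a triisopropylsiloxyethynyl group on C4 | CC(C)(C)[Si](C)(C)O[C@@H]1[C@@H](C#CO[Si](C(C)C)(C(C)C)C(C)C)c3c(OCc5ccccc5)cc(OCc5ccccc5)cc3O[C@@H]1c7ccc(OCc5ccccc5)cc7
A8 | alternative 2 | ring D phenol joining the upper flavan and the open lower chain | CC(C)(C)[Si](C)(C)O[C@@H]1[C@@H](c2c(O[Si](C(C)C)(C(C)C)C(C)C)cc(OCc5ccccc5)c(C[C@@H](O[Si](C)(C)C(C)(C)C)[C@@H](O[Si](CC)(CC)CC)c7ccc(OCc5ccccc5)c(OCc5ccccc5)c7)c2O)c3c(OCc5ccccc5)cc(OCc5ccccc5)cc3O[C@@H]1c7ccc(OCc5ccccc5)cc7
A9 | alternative 3 | diene with an α-aryl vinyl ether on O1 and a vinyl group on C4 | C=C(c7ccc(OCc5ccccc5)cc7)Oc2cc(OCc5ccccc5)cc(OCc5ccccc5)c2[C@@H](C=C)c2c(OCc5ccccc5)cc(OCc5ccccc5)c3c2O[C@H](c7ccc(OCc5ccccc5)c(OCc5ccccc5)c7)[C@H](O[Si](C)(C)C(C)(C)C)C3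
A10 | alternative 3 | 2,4-diaryl-4H-chromene (flav-2-ene) | C1(c7ccc(OCc5ccccc5)cc7)=C[C@@H](c2c(OCc5ccccc5)cc(OCc5ccccc5)c3c2O[C@H](c7ccc(OCc5ccccc5)c(OCc5ccccc5)c7)[C@H](O[Si](C)(C)C(C)(C)C)C3)c2c(OCc5ccccc5)cc(OCc5ccccc5)cc2O1
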